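The target slows long before the starting material is used up: the west run holds 0.1430 M of target at 140 min, with 0.107 M of starting material still in the flask.

| flask | starting material | free catalyst | time |
|---|---|---|---|
| west | 0.250 M | 0.0200 M |  |
| north | 0.250 M | 0.0100 M |  |
| south-east | 0.380 M | 0.0200 M |  |
| north-west | 0.610 M | 0.0200 M | 140 min |

| run | time / min | [target] / M |
|---|---|---|
| west run | 11 | 0.0419 |
| west run | 32 | 0.0834 |
| west run | 62 | 0.1161 |
| west run | 98 | 0.1365 |
| west run | 140 | 0.1430 |
| north run | 11 | 0.0133 |
| north run | 32 | 0.0341 |
| north run | 62 | 0.0499 |
| north run | 98 | 0.0585 |
| north run | 140 | 0.0637 |
| south-east run | 11 | 0.0499 |
| south-east run | 32 | 0.1217 |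
| south-east run | 62 | 0.1717 |
| south-east run | 98 | 0.1991 |
| south-east run | 140 | 0.2174 |

(each reading ± 0.002 M)

- apparent order in [starting material] of the starting rate, round the charge of the west run (the rate where two percent of its starting material have turned into target) (one fixed amount of target, the same in the runs compared)
- apparent order in [free catalyst] of the starting rate, round the charge of the west run (the rate where two percent of its starting material have turned into target)
- target in the north-west run at 140 min, as a share of the starting material charged

- Overall: starting material -> target, with free catalyst as catalyst.
- Constant volume, constant temperature.
- What is held in complexes is read along with the free species.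
- An order is taken over about fifteen percent of the charge, up and down.

Take the west run in slow motion. Over its first 11 min it makes target at 0.00381 M min⁻¹ on average. In the middle, from 32 min to 62 min, the rate is 0.00109 M min⁻¹, and at the end, from 98 min to 140 min, it is 1.55 × 10⁻⁴ M min⁻¹. Read so, the rate has fallen about 24.6-fold while the starting material fell 2.34-fold, a much larger drop, so we take the catalyst to be going as well.

Suppose, then, that the rate of making target over the rate of losing working catalyst is proportional to [starting material]. Dividing one rate by the other removes time: target made per catalyst lost, a turnover number, is proportional to [starting material]. Summed over a run, the log conversion L = ln([starting material at start]/[starting material now]) is proportional to the catalyst lost.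

At 140 min, L is 0.849 in the west run and 0.294 in the north run. Their difference over the difference in catalyst charge gives 55.5 L mol⁻¹, the log conversion per catalyst lost. The south-east run, with more starting material but the west run's catalyst, reads 0.849, the same, which is what the rule gives if both runs have lost the same catalyst by then.

If both runs are nearly finished at 140 min, the west run has lost 0.0153 M of working catalyst, and 0.00470 M of its charge makes no target. Our reckoning for the north-west run, with the same catalyst charge and taken as finished at 140 min, is 57.2%. If the starting rate follows working catalyst, the order in free catalyst is 1.31.

The forecast gives 0.42 and 1.7 for the orders in starting material and free catalyst and 53.5% for the north-west run, reading that “the catalyst is dying”.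

The flask gives 55.9% for the north-west run, 1.3 percentage points below our reckoning, with orders 0.72 in starting material and 1.3 in free catalyst, the latter as reckoned.

    free catalyst + starting material ⇌ catalyst-substrate complex, settled at all times (70.00 L mol⁻¹)
    catalyst-substrate complex + starting material ⇌ doubly bound catalyst, settled at all times (3.130 L mol⁻¹)
    doubly bound catalyst → target + catalyst-substrate complex (0.6720 min⁻¹)
    free catalyst + impurity → spent catalyst
    catalyst-substrate complex → spent catalyst + starting material (0.03360 min⁻¹)

The south-east run had made target equal to half of its starting material charged at 78.6 min, later than the 71.3 min of the west run. With our constant, the north-west run's L of 0.818 counts 0.0147 M of working catalyst lost by 140 min, and the south-east run at that halfway point counts 0.0125 M.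

Readings and results come from a simulation for substances that don't exist; scatter was added.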